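## Structural features

The target is a branched tetraflavanoid with seventeen free hydroxyls. Its core is a (+)-catechin unit K (2R,3S) whose phloroglucinol ring A is substituted at both free positions: C8 carries unit M and C6 carries unit S, each bonded through its own C4, and M carries a third unit T through a C4(T)–C6(M) bond. S, M and T are identical 7,3′,4′-trihydroxyflavan-3-ol (ent-fisetinidol) units with three contiguous stereocentres C2, C3 and C4 on the pyran ring C. All three share the absolute configuration (2S,3R) and the same relative arrangement: the C2 aryl group is trans to O3 and the interflavanyl bond at C4 is cis to O3. This makes eleven stereocentres in all. The catechol, resorcinol and phloroglucinol rings are sensitive to oxidants and base, and the benzylic C2–O1 ethers and the electron-rich diarylmethine C4 centres are sensitive to acid, so every oxygen is best kept as a benzyl ether until the last step. The real difficulty is twofold: regiocontrol between almost equivalent electron-rich positions (C6 against C8 of K, ring A of M against ring A of S), and the 2,3-trans-3,4-cis triad, which capture of a flavan-4-yl cation does not normally deliver. The key step exploits ring A of T (C4a, C5, C6, C7, C8, C8a; OH on C7, O1 on C8a). This ring is a 3-alkoxyphenol, the aromatised enol ether of a cyclohexane-1,3-dione, so C8a and C4a can be the carbonyl and α-carbon of a δ-lactone that already holds C2, C3 and C4, and C5–C8 can come from a four-carbon enone.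

## Logic of the disconnections

49 from 48: sixteen benzyl C–O bonds are cut. Benzyl is the only protecting group, so all phenols and carbinols are released together and the air-sensitive polyphenol exists only in the last flask. The forward hydrogenolysis must spare the benzylic C2–O1 bonds and the C4–aryl bonds.

48 from 45 (through 46 and 47): two hydrogens are formally added back across C5–C6, turning the phenol ring A of T into an enone. This replaces a regiochemical problem on an arene by a ring construction. The forward dehydrogenation must work without acid and without oxidants that attack benzyl ethers or C4–H.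

45 from 42 and 19: the bonds C4a–C5 and C8–C8a are cut, and O1–C8a changes from enol ether back to ester. This removes a whole carbocycle and leaves a δ-lactone whose three stereocentres are already in place. The forward step needs 1,4-addition to 19 without oligomerisation, ring closure only at the lactone carbonyl, and reclosure of O1 on C8a. 42 and 45 are kept fully benzylated; what is changed is the way 42 is reached, which now has a defined source of absolute configuration and defined arene regiochemistry.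

42 from 41, and 41 from 38 and 9: first C4–H is cut (conjugate reduction), then the C4(T)–C6(M) bond (cross-coupling). C4 is therefore set last, by hydride delivery anti to O3 on a rigid unsaturated lactone, and the C2/C3 pair arrives ready-made in 9. The forward coupling needs a metalated C6 of M and nowhere else.

38 from 37 and 36: the C6–Br bond and one O-benzyl bond are cut. In 36 the only free phenol of the molecule sits on ring A of M, so a phenol-directed bromination distinguishes M from S without an extra protecting group. The forward bromination must choose C6 over C8.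

36 from 26, 9 and 19 (through 27–35): the same coupling, reduction, annulation and aromatisation cycle builds unit M on C8 of K. The cut bonds are C4(M)–C8(K), C4–H, C4a–C5, C8–C8a and C5=C6. The C8 bromide of 26 marks the site.

26 from 14, 9 and 19 (through 15–25): the same cycle builds unit S on C6 of K. Unit S is made first so that its phenol is already benzylated when the phenol of M appears. This requires two different halogens in 14, of which only iodine is exchanged in the first coupling.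

14 from 13, 12, 11 and 10: C6–I, C8–Br and five O-benzyl bonds are cut. Bromination goes to C8 first, so iodine can only enter at C6.

9 from 8, 8 from 5 and 6, 5 from 3 and 4, 3 from 2 and 2 from 1: the cuts are the enol O–S bond, the lactone C–O and C3–C4 bonds (Claisen), and the C5–C6 bond of the lactone (aldol). One enantioselective anti-aldol sets C2 and C3 of all three ent-fisetinidol units, because 9 is used three times.

## Other disconnections considered

Alternative 1: The cut is at the three O1–C2 bonds of S, M and T. In the forward step a phosphine and an azodicarboxylate activate three benzylic C2 hydroxyls of the ring-opened precursor of A1, and each ring A phenol displaces with inversion (threefold Mitsunobu etherification) to give A1. The C2/C3 pairs would come from droxidopa (A2).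
- In its favour: three rings close in one operation, the arenes are used as bought so no ring A has to be built, and the step count would probably be lower than in the chosen plan. On step economy this alternative is the better one.
- Against it: C2 carries a 3,4-dialkoxyphenyl group, so the activated carbinol can ionise and inversion is not assured. The free C3 and C4 hydroxyls compete as nucleophiles (epoxide or oxetane). The nitrogen of A2 must be exchanged for oxygen. A1 still has three tertiary diaryl carbinols at C4, whose reduction through cations would have to give the less favoured 3,4-cis isomer three times.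
- Comparison: the origin of C2/C3 chirality (chiral pool against one asymmetric aldol) is about equal. Control of C4 and the integrity of C2 are weaker than in the chosen plan, where the C2–O bond is never broken and C4 is set on a lactone before ring A exists.

Alternative 2: The cut is at the C3–O and C4–O bonds of three epoxides. In the forward step a chiral salen–manganese oxidant with hypochlorite epoxidises the three chromene C3=C4 bonds of the tris-chromene precursor of A3, while 365 nm light opens and recloses the pyran rings so that C2 equilibrates and only the matched epimer reacts. The product is A3.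
- In its favour: the absolute configuration is catalytic and comes from one complex, cyclic aryl-conjugated cis-alkenes are the best substrate class for this epoxidation, and no chiral building block is needed. On the source of chirality this alternative is the better one.
- Against it: the alkenes are trisubstituted and carry a bulky flavanyl group on C4. The photogenerated quinone methides and the electron-rich rings are themselves open to oxidation and chlorination. A3 is a threefold tertiary, doubly benzylic epoxide prone to rearrangement. Replacing C4–O by C4–H with inversion at a tertiary diaryl carbon has no reliable precedent, and a cation pathway would lose the stereochemistry. Three independent resolutions must all succeed in one molecule.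
- Comparison: step economy could equal or beat the chosen plan. Mechanistic security is much lower, because the chosen plan sets each centre by a separately precedented step.

Alternative 3: The cut is at the three C2–C1′ bonds to the catechol rings B of S, M and T. In the forward step a nickel–bipyridine catalyst at a carbon cathode with a zinc anode couples three anomeric C2 chlorides with A5 to give A4, which is one hydrogenolysis away from the target.
- In its favour: it is highly convergent, rings B arrive ready-made, and nickel-mediated capture of anomeric radicals usually places the aryl group trans to the neighbouring alkoxy group, which is the 2,3-trans relation needed. The endgame is shorter than in the chosen plan (one step after the key step instead of three); this point goes to the alternative.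
- Against it: the tris(2-chloro) precursor still needs every C3 and C4 centre and all the arene regiochemistry, so the hard part is not removed. 2-Chlorochromans with a 3-alkoxy group are α-halo ethers that eliminate or ionise easily. The C2 configuration would rest on substrate control at three sites at once.
- Comparison: equal on the need to control C4, better on endgame length, worse on the security of C2. In the chosen plan C2 and C3 are set together in a small molecule and never touched again.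

Key step: step 25

Assumption (remark on the chemistry): the (R)-proline-derived diamine is taken to deliver the (2S,3S) anti-aldol 5; if its facial sense is the opposite, the (S)-proline-derived enantiomer of the same diamine is used and nothing else changes.

## Steps

Step 1
Reactants: 1 benzyloxyacetyl chloride
Product: 2 S-ethyl 2-(benzyloxy)ethanethioate
Conditions: EtSH, pyridine, CH2Cl2, 0 → 25 °C
Reagents that add atoms: ethanethiol, CCS
Why: Acyl substitution of an acid chloride by a thiol (thioesterification); no stereocentre is involved.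

Step 2
Reactants: 2 S-ethyl 2-(benzyloxy)ethanethioate
Product: 3 (Z)-{[2-(benzyloxy)-1-(ethylsulfanyl)ethenyl]oxy}trimethylsilane
Conditions: LiN(iPr)2, Me3SiCl, THF, −78 °C
Reagents that add atoms: chlorotrimethylsilane, C[Si](C)(C)Cl
Why: Kinetic enolisation of the thioester with O-silylation gives the silyl ketene thioacetal; the cyclic deprotonation transition state should place ethylsulfanyl cis to benzyloxy (Z).

Step 3
Reactants: 3 (Z)-silyl ketene thioacetal; 4 3,4-bis(benzyloxy)benzaldehyde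
Product: 5 S-ethyl (2S,3S)-2-(benzyloxy)-3-[3,4-bis(benzyloxy)phenyl]-3-hydroxypropanethioate
Conditions: Sn(OTf)2, (R)-1-ethyl-2-(piperidin-1-ylmethyl)pyrrolidine, Bu2Sn(OAc)2, CH2Cl2, −78 °C; aq. NaHCO3, then citric acid
Reagents that add atoms: none
Why: Asymmetric Mukaiyama aldol addition promoted by a chiral diamine complex of divalent tin triflate; α-benzyloxy silyl ketene thioacetals react through an open transition state with the benzyloxy oxygen bound to tin, which should give the anti adduct, and the diamine fixes the aldehyde face, so both centres (future flavan C3 and C2) are set here.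

Step 4
Reactants: 5 anti-aldol thioester; 6 methyl acetate
Product: 8 (5S,6S)-5-(benzyloxy)-6-[3,4-bis(benzyloxy)phenyl]oxane-2,4-dione, via keto ester 7 (not isolated)
Conditions: MeOAc, LiN(iPr)2 (4 equiv), THF, −78 °C; 5, −78 → −40 °C; 1 M NaOH, 25 °C; 1 M HCl to pH 3
Reagents that add atoms: none
Why: Crossed Claisen condensation of the thioester with the lithium enolate of methyl acetate, then base-mediated δ-lactonisation; the 1,3-dicarbonyl stays enolised toward C3 throughout, which should protect C5 from epimerisation and suppress retro-aldol cleavage.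

Step 5
Reactants: 8 pyran-2,4-dione
Product: 9 (5S,6S)-5-(benzyloxy)-6-[3,4-bis(benzyloxy)phenyl]-2-oxo-5,6-dihydro-2H-pyran-4-yl trifluoromethanesulfonate
Conditions: Tf2O, Et3N, CH2Cl2, −78 °C
Reagents that add atoms: trifluoromethanesulfonic anhydride, O=S(=O)(OS(=O)(=O)C(F)(F)F)C(F)(F)F
Why: O-Sulfonylation of the enol of a cyclic β-keto lactone at the C4 oxygen gives the vinylogous acyl triflate, the usual electrophile for cross-coupling at C4; low temperature and a weak amine base should leave C5 untouched.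

Step 6
Reactants: 10 (+)-catechin
Product: 11 5,7,3′,4′-tetra-O-benzyl-(+)-catechin
Conditions: BnBr, K2CO3, DMF, 25 °C
Reagents that add atoms: benzyl bromide, BrCc1ccccc1
Why: Williamson etherification of the four phenols under carbonate base; the secondary C3 hydroxyl is not alkylated and C2 should not epimerise at ambient temperature.

Step 7
Reactants: 11 tetra-O-benzylcatechin
Product: 12 3,5,7,3′,4′-penta-O-benzyl-(+)-catechin
Conditions: NaH, BnBr, Bu4NI (cat.), DMF, 0 → 25 °C
Reagents that add atoms: benzyl bromide, BrCc1ccccc1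
Why: Williamson etherification of the remaining secondary alkoxide.

Step 8
Reactants: 12 penta-O-benzylcatechin
Product: 13 8-bromo-penta-O-benzylcatechin
Conditions: NBS, CH2Cl2, −78 → 25 °C
Reagents that add atoms: N-bromosuccinimide, O=C1CCC(=O)N1Br
Why: Electrophilic aromatic bromination; 5,7-di-O-benzylflavan-3-ol derivatives react at C8 in preference to C6 at low temperature, and ring B is much less nucleophilic.

Step 9
Reactants: 13 8-bromo-penta-O-benzylcatechin
Product: 14 8-bromo-6-iodo-penta-O-benzylcatechin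
Conditions: NIS, CF3CO2H (cat.), CH2Cl2/MeCN, 0 → 25 °C
Reagents that add atoms: N-iodosuccinimide, O=C1CCC(=O)N1I
Why: Electrophilic iodination at C6, the only free position of the trioxygenated ring A; the two halogens now differ and can be addressed one after the other.

Step 10
Reactants: 14 8-bromo-6-iodo-penta-O-benzylcatechin; 9 enol triflate
Product: 17 8-bromo-penta-O-benzylcatechin bearing at C6 the (5R,6S)-5-(benzyloxy)-6-[3,4-bis(benzyloxy)phenyl]-2-oxo-5,6-dihydro-2H-pyran-4-yl group, via arylmagnesium chloride 15 (not isolated), via arylzinc chloride 16 (not isolated)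
Conditions: iPrMgCl·LiCl, THF, −20 °C; ZnCl2, −20 → 25 °C; 9, Pd(PPh3)4 (5 mol %), THF, 45 °C
Reagents that add atoms: none
Why: Iodine–magnesium exchange is far faster than bromine–magnesium exchange, so only C6 is metalated; transmetalation to zinc and Negishi coupling with the activated enol triflate forms the C4(S)–C6(K) bond, and zerovalent palladium with PPh3 should not insert into the hindered, electron-rich C8–Br bond at this temperature.

Step 11
Reactants: 17 unsaturated lactone of unit S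
Product: 18 8-bromo-penta-O-benzylcatechin bearing at C6 the (4S,5R,6S)-5-(benzyloxy)-6-[3,4-bis(benzyloxy)phenyl]-2-oxooxan-4-yl group
Conditions: [(Ph3P)CuH]6 (10 mol % Cu), PhMe2SiH, t-BuOH, PhMe, 25 °C
Reagents that add atoms: none
Why: Copper hydride conjugate reduction of an α,β-unsaturated lactone; allylic strain against the C4 aryl group holds the C5 benzyloxy group pseudoaxial, hydride should enter C4 anti to it, and the aryl group ends cis to O5 (flavan 3,4-cis); the saturated lactone and the aryl bromide are inert to this reagent.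

Step 12
Reactants: 18 lactone of unit S; 19 methyl vinyl ketone
Product: 22 8-bromo-penta-O-benzylcatechin bearing at C6 the (2S,3R,4S)-3-(benzyloxy)-2-[3,4-bis(benzyloxy)phenyl]-7-oxo-2,3,4,4a,5,6-hexahydro-7H-chromen-4-yl group (C4a epimers), via keto lactone 20 (not isolated), via hydroxy dione 21 (not isolated)
Conditions: LiN(iPr)2, THF, −78 °C; 19 (slow addition), −78 → −30 °C; KOtBu, −30 → 0 °C; AcOH; then PPTS, PhMe, 4 Å MS, 40 °C
Reagents that add atoms: none
Why: Michael–Claisen annulation as analysed under step 25: 1,4-addition of the lactone enolate, ring-opening acylation of the methyl ketone enolate at the lactone carbonyl, and mild acid reclosure of the pyran as a vinylogous ester; C2, C3 and C4 are not touched and the aryl bromide has no ortho hydrogen to lose.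

Step 13
Reactants: 22 hexahydrochromenone of unit S
Product: 23 the 7-(trimethylsilyloxy)-3,4,4a,5-tetrahydro-2H-chromene (silyl dienol ether) of 22
Conditions: LiN(iPr)2, Me3SiCl, THF, −78 °C
Reagents that add atoms: chlorotrimethylsilane, C[Si](C)(C)Cl
Why: Kinetic α′-deprotonation of the vinylogous ester at C6 and O-silylation give the cross-conjugated silyl dienol ether.

Step 14
Reactants: 23 silyl dienol ether of unit S
Product: 25 8-bromo-penta-O-benzylcatechin bearing at C6 the 3,3′,4′-tri-O-benzyl-ent-fisetinidol unit S with free 7-OH (2S,3R; 2,3-trans, 3,4-cis), via tetrahydrochromenone 24 (not isolated)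
Conditions: Pd(OAc)2 (1.1 equiv), MeCN, 25 °C
Reagents that add atoms: none
Why: Saegusa oxidation: palladation at C6 and β-hydride loss from C5 give a 4a-H cyclohexadienone that tautomerises at once to the phenol; ligand-free palladium metal formed at 25 °C is not expected to insert into the hindered aryl bromide.

Step 15
Reactants: 25 phenol of unit S
Product: 26 8-bromo-penta-O-benzylcatechin bearing at C6 the tetra-O-benzyl-ent-fisetinidol unit S
Conditions: BnBr, K2CO3, DMF, 25 °C
Reagents that add atoms: benzyl bromide, BrCc1ccccc1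
Why: Williamson etherification of the single phenol.

Step 16
Reactants: 26 bromide of the benzylated K–S dimer; 9 enol triflate
Product: 29 benzylated K–S dimer bearing at C8 of K the (5R,6S)-5-(benzyloxy)-6-[3,4-bis(benzyloxy)phenyl]-2-oxo-5,6-dihydro-2H-pyran-4-yl group, via aryllithium 27 (not isolated), via arylzinc chloride 28 (not isolated)
Conditions: t-BuLi (2 equiv), THF, −78 °C; ZnCl2, −78 → 25 °C; 9, Pd(OAc)2 (5 mol %), SPhos (10 mol %), THF, 45 °C
Reagents that add atoms: none
Why: Bromine–lithium exchange at −78 °C outruns benzylic deprotonation; the derived arylzinc couples with the enol triflate (Negishi coupling), the biarylphosphine ligand helping transmetalation of the di-ortho-substituted arylzinc, and the C4(M)–C8(K) bond forms at the site fixed by step 8.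

Step 17
Reactants: 29 unsaturated lactone of unit M
Product: 30 benzylated K–S dimer bearing at C8 of K the (4S,5R,6S)-5-(benzyloxy)-6-[3,4-bis(benzyloxy)phenyl]-2-oxooxan-4-yl group
Conditions: [(Ph3P)CuH]6 (10 mol % Cu), PhMe2SiH, t-BuOH, PhMe, 25 °C
Reagents that add atoms: none
Why: Copper hydride conjugate reduction as in step 11; hydride should enter C4 anti to the C5 benzyloxy group and give the 4,5-cis lactone.

Step 18
Reactants: 30 lactone of unit M; 19 methyl vinyl ketone
Product: 33 benzylated K–S dimer bearing at C8 of K the (2S,3R,4S)-3-(benzyloxy)-2-[3,4-bis(benzyloxy)phenyl]-7-oxo-2,3,4,4a,5,6-hexahydro-7H-chromen-4-yl group (C4a epimers), via keto lactone 31 (not isolated), via hydroxy dione 32 (not isolated)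
Conditions: LiN(iPr)2, THF, −78 °C; 19 (slow addition), −78 → −30 °C; KOtBu, −30 → 0 °C; AcOH; then PPTS, PhMe, 4 Å MS, 40 °C
Reagents that add atoms: none
Why: Michael–Claisen annulation as in step 25; the benzyl ethers of K and S carry no acidic hydrogen that competes with the lactone α-CH2.

Step 19
Reactants: 33 hexahydrochromenone of unit M
Product: 34 the 7-(trimethylsilyloxy)-3,4,4a,5-tetrahydro-2H-chromene (silyl dienol ether) of 33
Conditions: LiN(iPr)2, Me3SiCl, THF, −78 °C
Reagents that add atoms: chlorotrimethylsilane, C[Si](C)(C)Cl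
Why: Kinetic α′-enolisation at C6 and O-silylation, as in step 13.

Step 20
Reactants: 34 silyl dienol ether of unit M
Product: 36 benzylated M–K–S trimer with free 7-OH on unit M, via tetrahydrochromenone 35 (not isolated)
Conditions: Pd(OAc)2 (1.1 equiv), MeCN, 25 °C
Reagents that add atoms: none
Why: Saegusa oxidation and tautomerisation of the 4a-H dienone to the phenol, as in step 14.

Step 21
Reactants: 36 trimer with free 7-OH on unit M
Product: 37 6-bromo-7-hydroxy derivative of 36 (bromine on C6 of unit M)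
Conditions: NBS (1.0 equiv), iPr2NH (10 mol %), CH2Cl2, −78 → −20 °C
Reagents that add atoms: N-bromosuccinimide, O=C1CCC(=O)N1Br
Why: Amine-catalysed ortho-bromination of a phenol; unit M holds the only free phenol, and of its two ortho positions C6 (para to O1, unhindered) should react before C8, which lies between two oxygens, while the aryl ether rings are much slower at this temperature.

Step 22
Reactants: 37 bromophenol
Product: 38 benzylated M–K–S trimer with bromine on C6 of unit M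
Conditions: BnBr, K2CO3, DMF, 25 °C
Reagents that add atoms: benzyl bromide, BrCc1ccccc1
Why: Williamson etherification of the single phenol.

Step 23
Reactants: 38 bromide of the benzylated trimer; 9 enol triflate
Product: 41 benzylated M–K–S trimer bearing at C6 of M the (5R,6S)-5-(benzyloxy)-6-[3,4-bis(benzyloxy)phenyl]-2-oxo-5,6-dihydro-2H-pyran-4-yl group, via aryllithium 39 (not isolated), via arylzinc chloride 40 (not isolated)
Conditions: t-BuLi (2 equiv), THF, −78 °C; ZnCl2, −78 → 25 °C; 9, Pd(OAc)2 (5 mol %), SPhos (10 mol %), THF, 45 °C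
Reagents that add atoms: none
Why: Bromine–lithium exchange, transmetalation to zinc and Negishi coupling with the enol triflate form the C4(T)–C6(M) bond; this arylzinc has only one ortho substituent and should couple more easily than those of steps 10 and 16.

Step 24
Reactants: 41 unsaturated lactone of unit T
Product: 42 benzylated M–K–S trimer bearing at C6 of M the (4S,5R,6S)-5-(benzyloxy)-6-[3,4-bis(benzyloxy)phenyl]-2-oxooxan-4-yl group
Conditions: [(Ph3P)CuH]6 (10 mol % Cu), PhMe2SiH, t-BuOH, PhMe, 25 °C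
Reagents that add atoms: none
Why: Copper hydride conjugate reduction; hydride should be delivered to C4 anti to the pseudoaxial C5 benzyloxy group, which sets C4 of unit T with the aryl group cis to O3, and this centre is β to the carbonyl and cannot epimerise afterwards.

Step 25
Reactants: 42 δ-lactone of unit T on the benzylated trimer; 19 methyl vinyl ketone
Product: 45 benzylated M–K–S trimer bearing at C6 of M the (2S,3R,4S)-3-(benzyloxy)-2-[3,4-bis(benzyloxy)phenyl]-7-oxo-2,3,4,4a,5,6-hexahydro-7H-chromen-4-yl group (C4a epimers), via keto lactone 43 (not isolated), via hydroxy dione 44 (not isolated)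
Conditions: LiN(iPr)2 (1.1 equiv), THF, −78 °C; 19 (1.1 equiv, slow addition), −78 → −30 °C; KOtBu (2.5 equiv), −30 → 0 °C; AcOH; then PPTS, PhMe, 4 Å MS, 40 °C
Reagents that add atoms: none
Why: LiN(iPr)2 removes a proton from the lactone α-CH2 (C4a) and the lithium enolate adds 1,4 to 19, forming C4a–C5; any 1,2-adduct is a tertiary aldolate that should revert on warming and drain into the conjugate adduct. KOtBu then equilibrates the ketone enolates, and only the methyl (C8) enolate can reach the lactone carbonyl through a six-membered transition state (6-exo-trig acyl substitution), which forms C8–C8a, opens the lactone and is pulled forward by deprotonation of the new 1,3-dione. The expelled C2 alkoxide is a spectator whose C–O bond stays intact, so C2 keeps its configuration, and C3 and C4 carry no hydrogen acidic enough to be lost (C4 is β to the carbonyls). Weak acid then adds the C2 hydroxyl to the C8a carbonyl (6-exo-trig hemiketalisation; attack on C7 would need an eight-membered ring) and loss of water gives the vinylogous ester, which is ring C of unit T. The closest known reaction types are the Michael–Claisen synthesis of cyclohexane-1,3-diones from ester enolates and enones and the ring-opening Claisen acylation of ketone enolates by lactones. No lasting stereocentre is created: C4a forms as a mixture and is erased on aromatisation. The selectivities needed are 1,4- over 1,2-addition and single addition (secured by one equivalent of 19 added slowly at low temperature), closure of O1 on C8a (secured by ring size), and retention at C2 (secured by using only a pyridinium acid, too weak to ionise the electron-rich benzylic alcohol).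

Step 26
Reactants: 45 hexahydrochromenone of unit T
Product: 46 the 7-(trimethylsilyloxy)-3,4,4a,5-tetrahydro-2H-chromene (silyl dienol ether) of 45
Conditions: LiN(iPr)2, Me3SiCl, THF, −78 °C
Reagents that add atoms: chlorotrimethylsilane, C[Si](C)(C)Cl
Why: Kinetic α′-enolisation of the vinylogous ester at C6 and O-silylation; the alternative extended dienol ether would lead to the same phenol in the next step.

Step 27
Reactants: 46 silyl dienol ether of unit T
Product: 48 hexadeca-O-benzyl ether of the target with free 7-OH on unit T, via tetrahydrochromenone 47 (not isolated)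
Conditions: Pd(OAc)2 (1.1 equiv), MeCN, 25 °C
Reagents that add atoms: none
Why: Saegusa oxidation introduces the C5=C6 bond and the resulting 4a-H cyclohexadienone tautomerises to the C7 phenol, which completes ring A of unit T without any arene substitution step.

Step 28
Reactants: 48 hexadeca-O-benzyl ether
Product: 49 target tetraflavanoid CNP0126838.1
Conditions: H2 (1 atm), Pd(OH)2 on carbon, THF/MeOH/H2O, 25 °C
Reagents that add atoms: none
Why: Hydrogenolysis of sixteen benzyl ethers under neutral conditions; the cyclic benzylic C2–O1 ethers and the diarylmethine C4 centres are much slower to cleave than O-benzyl groups, so the eleven stereocentres should be untouched.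

## Compound list

1 | benzyloxyacetyl chloride | ClC(=O)COCc1ccccc1 | starting material
2 | S-ethyl 2-(benzyloxy)ethanethioate | CCSC(=O)COCc1ccccc1 | intermediate
3 | (Z)-{[2-(benzyloxy)-1-(ethylsulfanyl)ethenyl]oxy}trimethylsilane | CCS/C(O[Si](C)(C)C)=C\OCc1ccccc1 | intermediate
4 | 3,4-bis(benzyloxy)benzaldehyde | O=Cc1ccc(OCc2ccccc2)c(OCc2ccccc2)c1 | starting material
5 | S-ethyl (2S,3S)-2-(benzyloxy)-3-[3,4-bis(benzyloxy)phenyl]-3-hydroxypropanethioate (anti) | CCSC(=O)[C@@H](OCc1ccccc1)[C@@H](O)c1ccc(OCc2ccccc2)c(OCc2ccccc2)c1 | intermediate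
6 | methyl acetate | COC(C)=O | starting material
7 | methyl (4S,5S)-4-(benzyloxy)-5-[3,4-bis(benzyloxy)phenyl]-5-hydroxy-3-oxopentanoate | COC(=O)CC(=O)[C@@H](OCc1ccccc1)[C@@H](O)c1ccc(OCc2ccccc2)c(OCc2ccccc2)c1 | intermediate
8 | (5S,6S)-5-(benzyloxy)-6-[3,4-bis(benzyloxy)phenyl]oxane-2,4-dione (5,6-trans; present largely as the 4-hydroxy enol) | O=C1O[C@@H](c2ccc(OCc3ccccc3)c(OCc3ccccc3)c2)[C@H](OCc2ccccc2)C(=O)C1 | intermediate
9 | (5S,6S)-5-(benzyloxy)-6-[3,4-bis(benzyloxy)phenyl]-2-oxo-5,6-dihydro-2H-pyran-4-yl trifluoromethanesulfonate | O=C1O[C@@H](c2ccc(OCc3ccccc3)c(OCc3ccccc3)c2)[C@H](OCc2ccccc2)C(OS(=O)(=O)C(F)(F)F)=C1 | intermediate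
10 | (+)-catechin, (2R,3S) | Oc1cc(O)c2c(c1)O[C@H](c1ccc(O)c(O)c1)[C@@H](O)C2 | starting material
11 | (2R,3S)-5,7-bis(benzyloxy)-2-[3,4-bis(benzyloxy)phenyl]chroman-3-ol | c1c(OCc9ccccc9)cc(OCc9ccccc9)c2c1O[C@H](c1ccc(OCc9ccccc9)c(OCc9ccccc9)c1)[C@@H](O)C2 | intermediate
12 | (2R,3S)-3,5,7-tris(benzyloxy)-2-[3,4-bis(benzyloxy)phenyl]chromane (penta-O-benzylcatechin) | c1c(OCc9ccccc9)cc(OCc9ccccc9)c2c1O[C@H](c1ccc(OCc9ccccc9)c(OCc9ccccc9)c1)[C@@H](OCc9ccccc9)C2 | intermediate
13 | 8-bromo-penta-O-benzylcatechin | Brc1c(OCc9ccccc9)cc(OCc9ccccc9)c2c1O[C@H](c1ccc(OCc9ccccc9)c(OCc9ccccc9)c1)[C@@H](OCc9ccccc9)C2 | intermediate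
14 | 8-bromo-6-iodo-penta-O-benzylcatechin | Brc1c(OCc9ccccc9)c(I)c(OCc9ccccc9)c2c1O[C@H](c1ccc(OCc9ccccc9)c(OCc9ccccc9)c1)[C@@H](OCc9ccccc9)C2 | intermediate
15 | (8-bromo-penta-O-benzylcatechin-6-yl)magnesium chloride | Brc1c(OCc9ccccc9)c([Mg]Cl)c(OCc9ccccc9)c2c1O[C@H](c1ccc(OCc9ccccc9)c(OCc9ccccc9)c1)[C@@H](OCc9ccccc9)C2 | intermediate
16 | (8-bromo-penta-O-benzylcatechin-6-yl)zinc chloride | Brc1c(OCc9ccccc9)c([Zn]Cl)c(OCc9ccccc9)c2c1O[C@H](c1ccc(OCc9ccccc9)c(OCc9ccccc9)c1)[C@@H](OCc9ccccc9)C2 | intermediate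
17 | 8-bromo-penta-O-benzylcatechin with the (5R,6S)-5-(benzyloxy)-6-[3,4-bis(benzyloxy)phenyl]-2-oxo-5,6-dihydro-2H-pyran-4-yl group on C6 | Brc1c(OCc9ccccc9)c(C2=CC(=O)O[C@@H](c3ccc(OCc9ccccc9)c(OCc9ccccc9)c3)[C@@H]2OCc9ccccc9)c(OCc9ccccc9)c2c1O[C@H](c1ccc(OCc9ccccc9)c(OCc9ccccc9)c1)[C@@H](OCc9ccccc9)C2 | intermediate
18 | 8-bromo-penta-O-benzylcatechin with the (4S,5R,6S)-5-(benzyloxy)-6-[3,4-bis(benzyloxy)phenyl]-2-oxooxan-4-yl group on C6 (C4 aryl cis to O5, O5 trans to C6 aryl) | Brc1c(OCc9ccccc9)c([C@@H]2CC(=O)O[C@@H](c3ccc(OCc9ccccc9)c(OCc9ccccc9)c3)[C@@H]2OCc9ccccc9)c(OCc9ccccc9)c2c1O[C@H](c1ccc(OCc9ccccc9)c(OCc9ccccc9)c1)[C@@H](OCc9ccccc9)C2 | intermediate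
19 | methyl vinyl ketone (but-3-en-2-one) | CC(=O)C=C | starting material
20 | 18 carrying a 3-oxobutyl group on lactone C3 (C3 epimers) | Brc1c(OCc9ccccc9)c([C@@H]2C(CCC(C)=O)C(=O)O[C@@H](c3ccc(OCc9ccccc9)c(OCc9ccccc9)c3)[C@@H]2OCc9ccccc9)c(OCc9ccccc9)c2c1O[C@H](c1ccc(OCc9ccccc9)c(OCc9ccccc9)c1)[C@@H](OCc9ccccc9)C2 | intermediate
21 | 8-bromo-penta-O-benzylcatechin with the (1S,2R,3S)-2-(benzyloxy)-3-[3,4-bis(benzyloxy)phenyl]-1-(2,4-dioxocyclohexyl)-3-hydroxypropyl group on C6 | Brc1c(OCc9ccccc9)c([C@H](C2CCC(=O)CC2=O)[C@@H](OCc9ccccc9)[C@@H](O)c3ccc(OCc9ccccc9)c(OCc9ccccc9)c3)c(OCc9ccccc9)c2c1O[C@H](c1ccc(OCc9ccccc9)c(OCc9ccccc9)c1)[C@@H](OCc9ccccc9)C2 | intermediate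
22 | 8-bromo-penta-O-benzylcatechin with the (2S,3R,4S)-3-(benzyloxy)-2-[3,4-bis(benzyloxy)phenyl]-7-oxo-2,3,4,4a,5,6-hexahydro-7H-chromen-4-yl group on C6 (C4a epimers) | Brc1c(OCc9ccccc9)c([C@@H]2C3CCC(=O)C=C3O[C@@H](c3ccc(OCc9ccccc9)c(OCc9ccccc9)c3)[C@@H]2OCc9ccccc9)c(OCc9ccccc9)c2c1O[C@H](c1ccc(OCc9ccccc9)c(OCc9ccccc9)c1)[C@@H](OCc9ccccc9)C2 | intermediate
23 | silyl dienol ether of 22: 7-(trimethylsilyloxy)-3,4,4a,5-tetrahydro-2H-chromen-4-yl unit | Brc1c(OCc9ccccc9)c([C@@H]2C3CC=C(O[Si](C)(C)C)C=C3O[C@@H](c3ccc(OCc9ccccc9)c(OCc9ccccc9)c3)[C@@H]2OCc9ccccc9)c(OCc9ccccc9)c2c1O[C@H](c1ccc(OCc9ccccc9)c(OCc9ccccc9)c1)[C@@H](OCc9ccccc9)C2 | intermediate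
24 | 4a-H dienone of unit S: 7-oxo-2,3,4,4a-tetrahydro-7H-chromen-4-yl unit on C6 of 8-bromo-penta-O-benzylcatechin | Brc1c(OCc9ccccc9)c([C@@H]2C3C=CC(=O)C=C3O[C@@H](c3ccc(OCc9ccccc9)c(OCc9ccccc9)c3)[C@@H]2OCc9ccccc9)c(OCc9ccccc9)c2c1O[C@H](c1ccc(OCc9ccccc9)c(OCc9ccccc9)c1)[C@@H](OCc9ccccc9)C2 | intermediate
25 | 8-bromo-penta-O-benzylcatechin with the 3,3′,4′-tri-O-benzyl-ent-fisetinidol-4-yl unit S on C6 (2S,3R; 2,3-trans, 3,4-cis; 7-OH free) | Brc1c(OCc9ccccc9)c([C@@H]2c3ccc(O)cc3O[C@@H](c3ccc(OCc9ccccc9)c(OCc9ccccc9)c3)[C@@H]2OCc9ccccc9)c(OCc9ccccc9)c2c1O[C@H](c1ccc(OCc9ccccc9)c(OCc9ccccc9)c1)[C@@H](OCc9ccccc9)C2 | intermediate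
26 | 8-bromo-penta-O-benzylcatechin with the tetra-O-benzyl-ent-fisetinidol-4-yl unit S on C6 (benzylated K–S dimer bromide) | Brc1c(OCc9ccccc9)c([C@@H]2c3ccc(OCc9ccccc9)cc3O[C@@H](c3ccc(OCc9ccccc9)c(OCc9ccccc9)c3)[C@@H]2OCc9ccccc9)c(OCc9ccccc9)c2c1O[C@H](c1ccc(OCc9ccccc9)c(OCc9ccccc9)c1)[C@@H](OCc9ccccc9)C2 | intermediate
27 | C8 aryllithium of the benzylated K–S dimer | [Li]c1c(OCc9ccccc9)c([C@@H]2c3ccc(OCc9ccccc9)cc3O[C@@H](c3ccc(OCc9ccccc9)c(OCc9ccccc9)c3)[C@@H]2OCc9ccccc9)c(OCc9ccccc9)c2c1O[C@H](c1ccc(OCc9ccccc9)c(OCc9ccccc9)c1)[C@@H](OCc9ccccc9)C2 | intermediate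
28 | C8 arylzinc chloride of the benzylated K–S dimer | Cl[Zn]c1c(OCc9ccccc9)c([C@@H]2c3ccc(OCc9ccccc9)cc3O[C@@H](c3ccc(OCc9ccccc9)c(OCc9ccccc9)c3)[C@@H]2OCc9ccccc9)c(OCc9ccccc9)c2c1O[C@H](c1ccc(OCc9ccccc9)c(OCc9ccccc9)c1)[C@@H](OCc9ccccc9)C2 | intermediate
29 | benzylated K–S dimer with the (5R,6S)-5-(benzyloxy)-6-[3,4-bis(benzyloxy)phenyl]-2-oxo-5,6-dihydro-2H-pyran-4-yl group on C8 of K | O=C1O[C@@H](c2ccc(OCc9ccccc9)c(OCc9ccccc9)c2)[C@H](OCc9ccccc9)C(=C1)c1c(OCc9ccccc9)c([C@@H]2c3ccc(OCc9ccccc9)cc3O[C@@H](c3ccc(OCc9ccccc9)c(OCc9ccccc9)c3)[C@@H]2OCc9ccccc9)c(OCc9ccccc9)c2c1O[C@H](c1ccc(OCc9ccccc9)c(OCc9ccccc9)c1)[C@@H](OCc9ccccc9)C2 | intermediate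
30 | benzylated K–S dimer with the (4S,5R,6S)-5-(benzyloxy)-6-[3,4-bis(benzyloxy)phenyl]-2-oxooxan-4-yl group on C8 of K | O=C1O[C@@H](c2ccc(OCc9ccccc9)c(OCc9ccccc9)c2)[C@H](OCc9ccccc9)[C@@H](C1)c1c(OCc9ccccc9)c([C@@H]2c3ccc(OCc9ccccc9)cc3O[C@@H](c3ccc(OCc9ccccc9)c(OCc9ccccc9)c3)[C@@H]2OCc9ccccc9)c(OCc9ccccc9)c2c1O[C@H](c1ccc(OCc9ccccc9)c(OCc9ccccc9)c1)[C@@H](OCc9ccccc9)C2 | intermediate
31 | 30 carrying a 3-oxobutyl group on lactone C3 (C3 epimers) | O=C1O[C@@H](c2ccc(OCc9ccccc9)c(OCc9ccccc9)c2)[C@H](OCc9ccccc9)[C@@H](C1CCC(C)=O)c1c(OCc9ccccc9)c([C@@H]2c3ccc(OCc9ccccc9)cc3O[C@@H](c3ccc(OCc9ccccc9)c(OCc9ccccc9)c3)[C@@H]2OCc9ccccc9)c(OCc9ccccc9)c2c1O[C@H](c1ccc(OCc9ccccc9)c(OCc9ccccc9)c1)[C@@H](OCc9ccccc9)C2 | intermediate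
32 | benzylated K–S dimer with the (1S,2R,3S)-2-(benzyloxy)-3-[3,4-bis(benzyloxy)phenyl]-1-(2,4-dioxocyclohexyl)-3-hydroxypropyl group on C8 of K | O[C@@H](c2ccc(OCc9ccccc9)c(OCc9ccccc9)c2)[C@H](OCc9ccccc9)[C@@H](C1CCC(=O)CC1=O)c1c(OCc9ccccc9)c([C@@H]2c3ccc(OCc9ccccc9)cc3O[C@@H](c3ccc(OCc9ccccc9)c(OCc9ccccc9)c3)[C@@H]2OCc9ccccc9)c(OCc9ccccc9)c2c1O[C@H](c1ccc(OCc9ccccc9)c(OCc9ccccc9)c1)[C@@H](OCc9ccccc9)C2 | intermediate
33 | benzylated K–S dimer with the (2S,3R,4S)-3-(benzyloxy)-2-[3,4-bis(benzyloxy)phenyl]-7-oxo-2,3,4,4a,5,6-hexahydro-7H-chromen-4-yl group on C8 of K (C4a epimers) | O=C1CCC2C(=C1)O[C@@H](c1ccc(OCc9ccccc9)c(OCc9ccccc9)c1)[C@H](OCc9ccccc9)[C@@H]2c1c(OCc9ccccc9)c([C@@H]2c3ccc(OCc9ccccc9)cc3O[C@@H](c3ccc(OCc9ccccc9)c(OCc9ccccc9)c3)[C@@H]2OCc9ccccc9)c(OCc9ccccc9)c2c1O[C@H](c1ccc(OCc9ccccc9)c(OCc9ccccc9)c1)[C@@H](OCc9ccccc9)C2 | intermediate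
34 | silyl dienol ether of 33: 7-(trimethylsilyloxy)-3,4,4a,5-tetrahydro-2H-chromen-4-yl unit | C[Si](C)(C)OC1=CCC2C(=C1)O[C@@H](c1ccc(OCc9ccccc9)c(OCc9ccccc9)c1)[C@H](OCc9ccccc9)[C@@H]2c1c(OCc9ccccc9)c([C@@H]2c3ccc(OCc9ccccc9)cc3O[C@@H](c3ccc(OCc9ccccc9)c(OCc9ccccc9)c3)[C@@H]2OCc9ccccc9)c(OCc9ccccc9)c2c1O[C@H](c1ccc(OCc9ccccc9)c(OCc9ccccc9)c1)[C@@H](OCc9ccccc9)C2 | intermediate
35 | 4a-H dienone of unit M: 7-oxo-2,3,4,4a-tetrahydro-7H-chromen-4-yl unit on C8 of K | O=C1C=CC2C(=C1)O[C@@H](c1ccc(OCc9ccccc9)c(OCc9ccccc9)c1)[C@H](OCc9ccccc9)[C@@H]2c1c(OCc9ccccc9)c([C@@H]2c3ccc(OCc9ccccc9)cc3O[C@@H](c3ccc(OCc9ccccc9)c(OCc9ccccc9)c3)[C@@H]2OCc9ccccc9)c(OCc9ccccc9)c2c1O[C@H](c1ccc(OCc9ccccc9)c(OCc9ccccc9)c1)[C@@H](OCc9ccccc9)C2 | intermediate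
36 | benzylated M–K–S trimer with free 7-OH on unit M (M: 2S,3R; 2,3-trans, 3,4-cis; bonded C4→C8 of K) | Oc1ccc2c(c1)O[C@@H](c1ccc(OCc9ccccc9)c(OCc9ccccc9)c1)[C@H](OCc9ccccc9)[C@@H]2c1c(OCc9ccccc9)c([C@@H]2c3ccc(OCc9ccccc9)cc3O[C@@H](c3ccc(OCc9ccccc9)c(OCc9ccccc9)c3)[C@@H]2OCc9ccccc9)c(OCc9ccccc9)c2c1O[C@H](c1ccc(OCc9ccccc9)c(OCc9ccccc9)c1)[C@@H](OCc9ccccc9)C2 | intermediate
37 | 36 with bromine on C6 of unit M (7-OH free) | Brc1cc2c(cc1O)O[C@@H](c1ccc(OCc9ccccc9)c(OCc9ccccc9)c1)[C@H](OCc9ccccc9)[C@@H]2c1c(OCc9ccccc9)c([C@@H]2c3ccc(OCc9ccccc9)cc3O[C@@H](c3ccc(OCc9ccccc9)c(OCc9ccccc9)c3)[C@@H]2OCc9ccccc9)c(OCc9ccccc9)c2c1O[C@H](c1ccc(OCc9ccccc9)c(OCc9ccccc9)c1)[C@@H](OCc9ccccc9)C2 | intermediate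
38 | fully benzylated M–K–S trimer with bromine on C6 of unit M | Brc1cc2c(cc1OCc9ccccc9)O[C@@H](c1ccc(OCc9ccccc9)c(OCc9ccccc9)c1)[C@H](OCc9ccccc9)[C@@H]2c1c(OCc9ccccc9)c([C@@H]2c3ccc(OCc9ccccc9)cc3O[C@@H](c3ccc(OCc9ccccc9)c(OCc9ccccc9)c3)[C@@H]2OCc9ccccc9)c(OCc9ccccc9)c2c1O[C@H](c1ccc(OCc9ccccc9)c(OCc9ccccc9)c1)[C@@H](OCc9ccccc9)C2 | intermediate
39 | C6(M) aryllithium of the benzylated trimer | [Li]c1cc2c(cc1OCc9ccccc9)O[C@@H](c1ccc(OCc9ccccc9)c(OCc9ccccc9)c1)[C@H](OCc9ccccc9)[C@@H]2c1c(OCc9ccccc9)c([C@@H]2c3ccc(OCc9ccccc9)cc3O[C@@H](c3ccc(OCc9ccccc9)c(OCc9ccccc9)c3)[C@@H]2OCc9ccccc9)c(OCc9ccccc9)c2c1O[C@H](c1ccc(OCc9ccccc9)c(OCc9ccccc9)c1)[C@@H](OCc9ccccc9)C2 | intermediate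
40 | C6(M) arylzinc chloride of the benzylated trimer | Cl[Zn]c1cc2c(cc1OCc9ccccc9)O[C@@H](c1ccc(OCc9ccccc9)c(OCc9ccccc9)c1)[C@H](OCc9ccccc9)[C@@H]2c1c(OCc9ccccc9)c([C@@H]2c3ccc(OCc9ccccc9)cc3O[C@@H](c3ccc(OCc9ccccc9)c(OCc9ccccc9)c3)[C@@H]2OCc9ccccc9)c(OCc9ccccc9)c2c1O[C@H](c1ccc(OCc9ccccc9)c(OCc9ccccc9)c1)[C@@H](OCc9ccccc9)C2 | intermediate
41 | benzylated M–K–S trimer with the (5R,6S)-5-(benzyloxy)-6-[3,4-bis(benzyloxy)phenyl]-2-oxo-5,6-dihydro-2H-pyran-4-yl group on C6 of M | O=C1O[C@@H](c2ccc(OCc9ccccc9)c(OCc9ccccc9)c2)[C@H](OCc9ccccc9)C(=C1)c1cc2c(cc1OCc9ccccc9)O[C@@H](c1ccc(OCc9ccccc9)c(OCc9ccccc9)c1)[C@H](OCc9ccccc9)[C@@H]2c1c(OCc9ccccc9)c([C@@H]2c3ccc(OCc9ccccc9)cc3O[C@@H](c3ccc(OCc9ccccc9)c(OCc9ccccc9)c3)[C@@H]2OCc9ccccc9)c(OCc9ccccc9)c2c1O[C@H](c1ccc(OCc9ccccc9)c(OCc9ccccc9)c1)[C@@H](OCc9ccccc9)C2 | intermediate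
42 | benzylated M–K–S trimer with the (4S,5R,6S)-5-(benzyloxy)-6-[3,4-bis(benzyloxy)phenyl]-2-oxooxan-4-yl group on C6 of M (δ-lactone holding C2, C3, C4 of unit T) | O=C1O[C@@H](c2ccc(OCc9ccccc9)c(OCc9ccccc9)c2)[C@H](OCc9ccccc9)[C@@H](C1)c1cc2c(cc1OCc9ccccc9)O[C@@H](c1ccc(OCc9ccccc9)c(OCc9ccccc9)c1)[C@H](OCc9ccccc9)[C@@H]2c1c(OCc9ccccc9)c([C@@H]2c3ccc(OCc9ccccc9)cc3O[C@@H](c3ccc(OCc9ccccc9)c(OCc9ccccc9)c3)[C@@H]2OCc9ccccc9)c(OCc9ccccc9)c2c1O[C@H](c1ccc(OCc9ccccc9)c(OCc9ccccc9)c1)[C@@H](OCc9ccccc9)C2 | intermediate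
43 | 42 carrying a 3-oxobutyl group on lactone C3 (C3 epimers) | O=C1O[C@@H](c2ccc(OCc9ccccc9)c(OCc9ccccc9)c2)[C@H](OCc9ccccc9)[C@@H](C1CCC(C)=O)c1cc2c(cc1OCc9ccccc9)O[C@@H](c1ccc(OCc9ccccc9)c(OCc9ccccc9)c1)[C@H](OCc9ccccc9)[C@@H]2c1c(OCc9ccccc9)c([C@@H]2c3ccc(OCc9ccccc9)cc3O[C@@H](c3ccc(OCc9ccccc9)c(OCc9ccccc9)c3)[C@@H]2OCc9ccccc9)c(OCc9ccccc9)c2c1O[C@H](c1ccc(OCc9ccccc9)c(OCc9ccccc9)c1)[C@@H](OCc9ccccc9)C2 | intermediate
44 | benzylated M–K–S trimer with the (1S,2R,3S)-2-(benzyloxy)-3-[3,4-bis(benzyloxy)phenyl]-1-(2,4-dioxocyclohexyl)-3-hydroxypropyl group on C6 of M | O[C@@H](c2ccc(OCc9ccccc9)c(OCc9ccccc9)c2)[C@H](OCc9ccccc9)[C@@H](C1CCC(=O)CC1=O)c1cc2c(cc1OCc9ccccc9)O[C@@H](c1ccc(OCc9ccccc9)c(OCc9ccccc9)c1)[C@H](OCc9ccccc9)[C@@H]2c1c(OCc9ccccc9)c([C@@H]2c3ccc(OCc9ccccc9)cc3O[C@@H](c3ccc(OCc9ccccc9)c(OCc9ccccc9)c3)[C@@H]2OCc9ccccc9)c(OCc9ccccc9)c2c1O[C@H](c1ccc(OCc9ccccc9)c(OCc9ccccc9)c1)[C@@H](OCc9ccccc9)C2 | intermediate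
45 | benzylated M–K–S trimer with the (2S,3R,4S)-3-(benzyloxy)-2-[3,4-bis(benzyloxy)phenyl]-7-oxo-2,3,4,4a,5,6-hexahydro-7H-chromen-4-yl group on C6 of M (C4a epimers) | O=C1CCC2C(=C1)O[C@@H](c1ccc(OCc9ccccc9)c(OCc9ccccc9)c1)[C@H](OCc9ccccc9)[C@@H]2c1cc2c(cc1OCc9ccccc9)O[C@@H](c1ccc(OCc9ccccc9)c(OCc9ccccc9)c1)[C@H](OCc9ccccc9)[C@@H]2c1c(OCc9ccccc9)c([C@@H]2c3ccc(OCc9ccccc9)cc3O[C@@H](c3ccc(OCc9ccccc9)c(OCc9ccccc9)c3)[C@@H]2OCc9ccccc9)c(OCc9ccccc9)c2c1O[C@H](c1ccc(OCc9ccccc9)c(OCc9ccccc9)c1)[C@@H](OCc9ccccc9)C2 | intermediate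
46 | silyl dienol ether of 45: 7-(trimethylsilyloxy)-3,4,4a,5-tetrahydro-2H-chromen-4-yl unit | C[Si](C)(C)OC1=CCC2C(=C1)O[C@@H](c1ccc(OCc9ccccc9)c(OCc9ccccc9)c1)[C@H](OCc9ccccc9)[C@@H]2c1cc2c(cc1OCc9ccccc9)O[C@@H](c1ccc(OCc9ccccc9)c(OCc9ccccc9)c1)[C@H](OCc9ccccc9)[C@@H]2c1c(OCc9ccccc9)c([C@@H]2c3ccc(OCc9ccccc9)cc3O[C@@H](c3ccc(OCc9ccccc9)c(OCc9ccccc9)c3)[C@@H]2OCc9ccccc9)c(OCc9ccccc9)c2c1O[C@H](c1ccc(OCc9ccccc9)c(OCc9ccccc9)c1)[C@@H](OCc9ccccc9)C2 | intermediate
47 | 4a-H dienone of unit T: 7-oxo-2,3,4,4a-tetrahydro-7H-chromen-4-yl unit on C6 of M | O=C1C=CC2C(=C1)O[C@@H](c1ccc(OCc9ccccc9)c(OCc9ccccc9)c1)[C@H](OCc9ccccc9)[C@@H]2c1cc2c(cc1OCc9ccccc9)O[C@@H](c1ccc(OCc9ccccc9)c(OCc9ccccc9)c1)[C@H](OCc9ccccc9)[C@@H]2c1c(OCc9ccccc9)c([C@@H]2c3ccc(OCc9ccccc9)cc3O[C@@H](c3ccc(OCc9ccccc9)c(OCc9ccccc9)c3)[C@@H]2OCc9ccccc9)c(OCc9ccccc9)c2c1O[C@H](c1ccc(OCc9ccccc9)c(OCc9ccccc9)c1)[C@@H](OCc9ccccc9)C2 | intermediate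
48 | hexadeca-O-benzyl ether of the target (all hydroxyls benzylated except 7-OH of unit T) | Oc1ccc2c(c1)O[C@@H](c1ccc(OCc9ccccc9)c(OCc9ccccc9)c1)[C@H](OCc9ccccc9)[C@@H]2c1cc2c(cc1OCc9ccccc9)O[C@@H](c1ccc(OCc9ccccc9)c(OCc9ccccc9)c1)[C@H](OCc9ccccc9)[C@@H]2c1c(OCc9ccccc9)c([C@@H]2c3ccc(OCc9ccccc9)cc3O[C@@H](c3ccc(OCc9ccccc9)c(OCc9ccccc9)c3)[C@@H]2OCc9ccccc9)c(OCc9ccccc9)c2c1O[C@H](c1ccc(OCc9ccccc9)c(OCc9ccccc9)c1)[C@@H](OCc9ccccc9)C2 | intermediate
49 | CNP0126838.1: catechin K (2R,3S) carrying ent-fisetinidol S (C4→C6) and ent-fisetinidol M (C4→C8), M carrying ent-fisetinidol T (C4→C6); S, M, T each 2S,3R, 2,3-trans, 3,4-cis | Oc1ccc2c(c1)O[C@@H](c1ccc(O)c(O)c1)[C@H](O)[C@@H]2c1cc2c(cc1O)O[C@@H](c1ccc(O)c(O)c1)[C@H](O)[C@@H]2c1c(O)c([C@@H]2c3ccc(O)cc3O[C@@H](c3ccc(O)c(O)c3)[C@@H]2O)c(O)c2c1O[C@H](c1ccc(O)c(O)c1)[C@@H](O)C2 | target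

## Step count and risks

Total: 28 steps. Longest linear sequence: 24 steps (steps 1–5 and 10–28, counted from 1); counted from 10 the sequence is 23 steps (steps 6–28).

Step 25 (the key step; the same applies to its earlier runs in steps 12 and 18). The most likely failure is anionic oligomerisation of 19, together with 1,2-addition or a second Michael addition, because 19 is an unhindered, base-sensitive acceptor and the first adduct is itself an enolate. A second concern is ionisation of the electron-rich benzylic C2 alcohol during the acid stage, which would scramble C2. The fallback replaces conjugate addition by alkylation. It sets out from 42: the lithium enolate is alkylated with 2-(2-iodoethyl)-2-methyl-1,3-dioxolane in THF/DMPU to give the ketal lactone F1, and PPTS in wet acetone releases the ketone. This comes back to the route at 43, which is carried to 45 by the KOtBu and PPTS stages of step 25.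

Step 10 (and steps 16 and 23). The most likely failure is slow transmetalation of the di-ortho-substituted arylzinc, which leaves time for protodemetalation and for base-induced opening of the enol triflate. The fallback replaces cross-coupling by carbonyl addition and olefination. Thioester 5 is converted with MeNHOMe·HCl and iPrMgCl into the N-methoxy-N-methylamide F2. Its hydroxyl is deprotonated with iPrMgCl, and the arylmagnesium chloride 15 (made from 14 as in step 10) is added to give the β-hydroxy ketone F3. Esterification with diethylphosphonoacetic acid and a carbodiimide gives the phosphonoacetate F4, and an intramolecular Horner–Wadsworth–Emmons reaction (LiCl, DBU, MeCN) closes the unsaturated lactone. The fallback sets out from 15 and 5 and comes back at 17.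

Step 11 (and steps 17 and 24). The most likely failure is lack of conversion, because the perpendicular 2,6-dioxygenated aryl group shields C4 from the bulky phosphine-bound copper hydride; weak facial discrimination is the second concern.

Step 14 (and steps 20 and 27). The most likely failure is incomplete dehydrogenation, with hydrolysis of the silyl dienol ether back to the enone; in step 14 loss of the C8 bromide through insertion of the palladium formed is a further risk. The fallback is selenoxide elimination. It sets out from 22: kinetic enolisation with LiN(iPr)2 and trapping with PhSeCl give the C6 phenylselenide F5, and H2O2 with pyridine at 0 °C brings about syn-elimination to the dienone 24. This comes back to the route at 25 after tautomerisation.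

## Further compounds

F1 | step 25 | 42 alkylated on lactone C3 with a 2-(2-methyl-1,3-dioxolan-2-yl)ethyl group (C3 epimers) | O=C1O[C@@H](c2ccc(OCc9ccccc9)c(OCc9ccccc9)c2)[C@H](OCc9ccccc9)[C@@H](C1CCC2(C)OCCO2)c1cc2c(cc1OCc9ccccc9)O[C@@H](c1ccc(OCc9ccccc9)c(OCc9ccccc9)c1)[C@H](OCc9ccccc9)[C@@H]2c1c(OCc9ccccc9)c([C@@H]2c3ccc(OCc9ccccc9)cc3O[C@@H](c3ccc(OCc9ccccc9)c(OCc9ccccc9)c3)[C@@H]2OCc9ccccc9)c(OCc9ccccc9)c2c1O[C@H](c1ccc(OCc9ccccc9)c(OCc9ccccc9)c1)[C@@H](OCc9ccccc9)C2
F2 | step 10 | (2S,3S)-2-(benzyloxy)-3-[3,4-bis(benzyloxy)phenyl]-3-hydroxy-N-methoxy-N-methylpropanamide | CON(C)C(=O)[C@@H](OCc1ccccc1)[C@@H](O)c1ccc(OCc2ccccc2)c(OCc2ccccc2)c1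
F3 | step 10 | 8-bromo-penta-O-benzylcatechin with the (2S,3S)-2-(benzyloxy)-3-[3,4-bis(benzyloxy)phenyl]-3-hydroxypropanoyl group on C6 | Brc1c(OCc9ccccc9)c(C(=O)[C@@H](OCc9ccccc9)[C@@H](O)c3ccc(OCc9ccccc9)c(OCc9ccccc9)c3)c(OCc9ccccc9)c2c1O[C@H](c1ccc(OCc9ccccc9)c(OCc9ccccc9)c1)[C@@H](OCc9ccccc9)C2
F4 | step 10 | diethylphosphonoacetate ester of F3 | Brc1c(OCc9ccccc9)c(C(=O)[C@@H](OCc9ccccc9)[C@@H](OC(=O)CP(=O)(OCC)OCC)c3ccc(OCc9ccccc9)c(OCc9ccccc9)c3)c(OCc9ccccc9)c2c1O[C@H](c1ccc(OCc9ccccc9)c(OCc9ccccc9)c1)[C@@H](OCc9ccccc9)C2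
F5 | step 14 | 22 with a phenylselanyl group on C6 of the hexahydrochromenone (C6 epimers) | Brc1c(OCc9ccccc9)c([C@@H]2C3CC([Se]c4ccccc4)C(=O)C=C3O[C@@H](c3ccc(OCc9ccccc9)c(OCc9ccccc9)c3)[C@@H]2OCc9ccccc9)c(OCc9ccccc9)c2c1O[C@H](c1ccc(OCc9ccccc9)c(OCc9ccccc9)c1)[C@@H](OCc9ccccc9)C2
A1 | alternative 1 | tris(4-hydroxy-4-aryl) 2,3-trans-flavan-3-ol tetramer, phenols benzylated (either C4 epimer) | c9ccccc9COc1ccc2c(c1)O[C@@H](c1ccc(OCc9ccccc9)c(OCc9ccccc9)c1)[C@H](O)C2(O)c1cc2c(cc1OCc9ccccc9)O[C@@H](c1ccc(OCc9ccccc9)c(OCc9ccccc9)c1)[C@H](O)C2(O)c1c(OCc9ccccc9)c(C2(O)c3ccc(OCc9ccccc9)cc3O[C@@H](c3ccc(OCc9ccccc9)c(OCc9ccccc9)c3)[C@@H]2O)c(OCc9ccccc9)c2c1O[C@H](c1ccc(OCc9ccccc9)c(OCc9ccccc9)c1)[C@@H](OCc9ccccc9)C2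
A2 | alternative 1 | droxidopa, (2S,3R)-2-amino-3-(3,4-dihydroxyphenyl)-3-hydroxypropanoic acid | N[C@@H]([C@H](O)c1ccc(O)c(O)c1)C(=O)O
A3 | alternative 2 | tris(3,4-epoxide) of the benzylated tetramer | c9ccccc9COc1ccc2c(c1)O[C@@H](c1ccc(OCc9ccccc9)c(OCc9ccccc9)c1)[C@@H]4O[C@]24c1cc2c(cc1OCc9ccccc9)O[C@@H](c1ccc(OCc9ccccc9)c(OCc9ccccc9)c1)[C@@H]4O[C@]24c1c(OCc9ccccc9)c([C@@]24c3ccc(OCc9ccccc9)cc3O[C@@H](c3ccc(OCc9ccccc9)c(OCc9ccccc9)c3)[C@@H]2O4)c(OCc9ccccc9)c2c1O[C@H](c1ccc(OCc9ccccc9)c(OCc9ccccc9)c1)[C@@H](OCc9ccccc9)C2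
A4 | alternative 3 | heptadeca-O-benzyl ether of the target | c9ccccc9COc1ccc2c(c1)O[C@@H](c1ccc(OCc9ccccc9)c(OCc9ccccc9)c1)[C@H](OCc9ccccc9)[C@@H]2c1cc2c(cc1OCc9ccccc9)O[C@@H](c1ccc(OCc9ccccc9)c(OCc9ccccc9)c1)[C@H](OCc9ccccc9)[C@@H]2c1c(OCc9ccccc9)c([C@@H]2c3ccc(OCc9ccccc9)cc3O[C@@H](c3ccc(OCc9ccccc9)c(OCc9ccccc9)c3)[C@@H]2OCc9ccccc9)c(OCc9ccccc9)c2c1O[C@H](c1ccc(OCc9ccccc9)c(OCc9ccccc9)c1)[C@@H](OCc9ccccc9)C2
A5 | alternative 3 | 4-bromo-1,2-bis(benzyloxy)benzene | Brc1ccc(OCc2ccccc2)c(OCc2ccccc2)c1
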